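**Plan**
1. Numbering: ring C1(CH3)=C2H–C3H2–C4H2–C5(H)(CH3)–C6(CH3)(chain); chain C7–C16 with methyls on C9 and C13; butenolide C17 (β-carbon) to C20.
2. Cuts, last bond first: C16–C17 (alkylzinc + 4-bromofuranone); C14–C15 and C10–C11 (each behind an alkyne carboalumination that sets an E trisubstituted alkene); then C1–C6 and C4–C5 of the ring by a [4+2] cycloaddition.
3. Enabling feature: C5 and C6 are adjacent ring carbons whose cis methyl and C7 chain are the β- and α-substituents of an (E)-2-alkylbut-2-enal, the C6 methyl being its formyl group; C3 lies 1,4 to C6, where the oxygen of a 2-silyloxy diene lands.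
4. Forward order: the cyclohexene is made first. The C3 oxygen then places the alkene at C1=C2 and leaves together with the formyl oxygen; a bare C2=C3 alkene could drift to C4=C5 as easily as to C1=C2, both being trisubstituted. The chain is grown outwards from C9 and the intact butenolide is attached last.
5. Stereochemistry: C5/C6 relative configuration from the E enal geometry (suprafacial addition), absolute configuration from a chiral oxazaborolidinium catalyst; both chain alkenes from syn carboalumination and stereoretentive couplings.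

Key step: step 4

Assumption: the sense of induction follows the usual binding model of 2-substituted enals on the (S)-proline-derived oxazaborolidinium ion (diene enters at the C6 Re face); if the adduct proved antipodal, the (R)-catalyst would be used with no other change.

**Step 1**
Reactants: 1 (E)-but-2-enal
Product: 2 (Z)-2-iodobut-2-enal
Conditions: I2, K2CO3, DMAP (cat.), THF/H2O, rt
Reagents that add atoms: iodine II
Why: Baylis–Hillman-type α-iodination, in which DMAP adds to C3, the enolate is iodinated at C2 and loss of DMAP returns the alkene with iodine cis to methyl (formyl trans to methyl).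

**Step 2**
Reactants: 2 (Z)-2-iodobut-2-enal; 3 (3-ethoxy-3-oxopropyl)zinc bromide
Product: 4 ethyl (4E)-4-formylhex-4-enoate
Conditions: Pd2(dba)3 (2.5 mol %), P(2-furyl)3 (10 mol %), THF, 0 °C to rt
Reagents that add atoms: none
Why: Negishi sp2–sp3 coupling with retention at the alkenyl iodide, so the new chain sits cis to the methyl and the formyl group trans to it (E), while the ester-stabilised zinc homoenolate does not add to the aldehyde.

**Step 3**
Reactants: 5 (3E)-pent-3-en-2-one
Product: 6 triisopropyl[(3E)-penta-1,3-dien-2-yloxy]silane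
Conditions: i-Pr3SiOSO2CF3, Et3N, Et2O, 0 °C to rt
Reagents that add atoms: triisopropylsilyl trifluoromethanesulfonate CC(C)[Si](OS(=O)(=O)C(F)(F)F)(C(C)C)C(C)C
Why: Soft enolisation (silyl triflate/amine) at the methyl ketone gives the cross-conjugated 2-silyloxy diene with the E propenyl unit untouched, the bulky silyl group being chosen to survive the acidic cycloaddition catalyst.

**Step 4**
Reactants: 4 ethyl (4E)-4-formylhex-4-enoate; 6 triisopropyl[(3E)-penta-1,3-dien-2-yloxy]silane
Product: 7 ethyl 3-[(1S,2R,6R)-1-formyl-2,6-dimethyl-4-(triisopropylsilyloxy)cyclohex-3-en-1-yl]propanoate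
Conditions: (S)-tetrahydro-1-(2-methylphenyl)-3,3-diphenyl-1H,3H-pyrrolo[1,2-c][1,3,2]oxazaborole (20 mol %), (CF3SO2)2NH (18 mol %), CH2Cl2, −78 °C; 4, then 6 (1.5 equiv), −78 to −40 °C
Reagents that add atoms: none
Why: The protonated oxazaborolidine binds the formyl oxygen of 4, holds the formyl C–H against its ring oxygen and stacks the s-trans enal over a phenyl group, so diene 6 adds to the open C6 Re face in a concerted, asynchronous, suprafacial Diels–Alder [4+2] in which C4–C5 forms ahead of C1–C6. The closest known reaction is the oxazaborolidinium triflimide-catalysed Diels–Alder addition of 2-substituted enals to 2-silyloxy and 1-alkyl dienes. The cyclohexene ring closes by intermolecular [4+2] cycloaddition, both σ bonds being made on one face of each partner. C6 is set by the catalyst-controlled face; C5 follows from the E geometry of the enal (methyl cis to the C7 chain, trans to formyl); C1 is set by the endo placement of formyl but becomes sp2 in step 5, so either C1 epimer serves. The step needs regio- and facial selectivity: the C3 silyloxy and C1 methyl groups both enlarge the diene HOMO coefficient at C4, which therefore bonds to the electrophilic β-carbon C5 and leaves C1 to meet C6, and the face is fixed by the catalyst.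

**Step 5**
Reactants: 7 ethyl 3-[(1S,2R,6R)-1-formyl-2,6-dimethyl-4-(triisopropylsilyloxy)cyclohex-3-en-1-yl]propanoate
Product: 8 ethyl 3-[(1S,6R)-1-formyl-2,6-dimethyl-4-oxocyclohex-2-en-1-yl]propanoate
Conditions: Pd(OAc)2 (1.1 equiv), DMSO, 40 °C
Reagents that add atoms: none
Why: Saegusa–Ito oxidation, in which the C2=C3 silyl enol ether passes to a C2 palladium enolate whose only β-hydrogen is on C1, so β-hydride elimination gives the C1=C2 enone regiospecifically and removes the C1 stereocentre without touching C5 or C6.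

**Step 6**
Reactants: 8 ethyl 3-[(1S,6R)-1-formyl-2,6-dimethyl-4-oxocyclohex-2-en-1-yl]propanoate
Product: 9 ethyl 3-[(8S,9R)-8-(1,3-dithiolan-2-yl)-7,9-dimethyl-1,4-dithiaspiro[4.5]dec-6-en-8-yl]propanoate
Conditions: HS(CH2)2SH (4 equiv), BF3·OEt2, CH2Cl2, 0 °C to rt
Reagents that add atoms: ethane-1,2-dithiol SCCS
Why: Lewis acid-promoted dithioacetalisation of both carbonyl groups, the alkene being unable to leave C1=C2 because C6 is quaternary.

**Step 7**
Reactants: 9 ethyl 3-[(8S,9R)-8-(1,3-dithiolan-2-yl)-7,9-dimethyl-1,4-dithiaspiro[4.5]dec-6-en-8-yl]propanoate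
Product: 10 ethyl 3-[(1R,6R)-1,2,6-trimethylcyclohex-2-en-1-yl]propanoate
Conditions: Raney Ni (W-2, excess), EtOH, reflux
Reagents that add atoms: none
Why: Mozingo desulfurisation (C–S hydrogenolysis on nickel) turns the dithiolanyl group into the C6 methyl and the thioketal into the C3 methylene, as in the classical conversion of 4-en-3-one thioketals into 4-enes, and should leave the ester and the trisubstituted alkene alone.

**Step 8**
Reactants: 10 ethyl 3-[(1R,6R)-1,2,6-trimethylcyclohex-2-en-1-yl]propanoate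
Product: 12 (5R,6R)-6-(but-3-yn-1-yl)-1,5,6-trimethylcyclohex-1-ene, via C9 aldehyde 11 (not isolated)
Conditions: i-Bu2AlH (1.1 equiv), CH2Cl2, −78 °C; then MeOH, K2CO3, dimethyl (1-diazo-2-oxopropyl)phosphonate, −78 °C to rt
Reagents that add atoms: dimethyl (1-diazo-2-oxopropyl)phosphonate COP(=O)(OC)C(=[N+]=[N-])C(C)=O
Why: Partial ester reduction to the aluminium hemiacetal followed in the same flask by Ohira–Bestmann (Seyferth–Gilbert) homologation of the released aldehyde 11, which adds C10 as the alkyne terminus and does not touch the ring stereocentres.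

**Step 9**
Reactants: 12 (5R,6R)-6-(but-3-yn-1-yl)-1,5,6-trimethylcyclohex-1-ene
Product: 14 (5R,6R)-6-[(3E)-4-iodo-3-methylbut-3-en-1-yl]-1,5,6-trimethylcyclohex-1-ene, via alkenyldimethylalane 13 (not isolated)
Conditions: Me3Al (2 equiv), Cp2ZrCl2 (0.25 equiv), CH2Cl2, 0 °C to rt; then I2, THF, −30 to 0 °C
Reagents that add atoms: trimethylaluminium C[Al](C)C; iodine II
Why: Zirconium-catalysed Negishi carboalumination adds methyl (to C9) and aluminium syn across the terminal alkyne, and iodinolysis of the C–Al bond with retention gives the E alkenyl iodide, the trisubstituted ring alkene being inert.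

**Step 10**
Reactants: 14 (5R,6R)-6-[(3E)-4-iodo-3-methylbut-3-en-1-yl]-1,5,6-trimethylcyclohex-1-ene; 15 (4-bromobut-1-yn-1-yl)trimethylsilane
Product: 17 trimethyl[(5E)-6-methyl-8-[(1R,6R)-1,2,6-trimethylcyclohex-2-en-1-yl]oct-5-en-1-yn-1-yl]silane, via alkynylalkylzinc bromide 16 (not isolated)
Conditions: 15, Zn dust, LiCl, THF, 50 °C; then 14, PdCl2(dppf) (5 mol %), THF, rt
Reagents that add atoms: none
Why: Negishi coupling of the alkenyl iodide with a homopropargylic alkylzinc forms C10–C11 with retention of the C9=C10 geometry.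

**Step 11**
Reactants: 17 trimethyl[(5E)-6-methyl-8-[(1R,6R)-1,2,6-trimethylcyclohex-2-en-1-yl]oct-5-en-1-yn-1-yl]silane
Product: 18 (5R,6R)-1,5,6-trimethyl-6-[(3E)-3-methyloct-3-en-7-yn-1-yl]cyclohex-1-ene
Conditions: K2CO3, MeOH, rt
Reagents that add atoms: none
Why: Base-mediated methanolysis of the alkynyl C–Si bond (protodesilylation) frees the terminal alkyne.

**Step 12**
Reactants: 18 (5R,6R)-1,5,6-trimethyl-6-[(3E)-3-methyloct-3-en-7-yn-1-yl]cyclohex-1-ene
Product: 21 (3E,7E)-4,8-dimethyl-10-[(1R,6R)-1,2,6-trimethylcyclohex-2-en-1-yl]deca-3,7-dien-1-ol, via alkenyldimethylalane 19 (not isolated), via lithium alkenylalanate 20 (not isolated)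
Conditions: Me3Al (2 equiv), Cp2ZrCl2 (0.25 equiv), CH2Cl2, rt; volatiles removed; n-BuLi, hexane/THF, −78 °C; ethylene oxide, −78 to 0 °C
Reagents that add atoms: trimethylaluminium C[Al](C)C; ethylene oxide C1CO1
Why: A second syn carboalumination sets the E C13=C14 alkene, and the more nucleophilic alkenylalanate formed with n-BuLi opens ethylene oxide with retention at C14, adding C15, C16 and the hydroxyl.

**Step 13**
Reactants: 21 (3E,7E)-4,8-dimethyl-10-[(1R,6R)-1,2,6-trimethylcyclohex-2-en-1-yl]deca-3,7-dien-1-ol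
Product: 22 (5R,6R)-6-[(3E,7E)-10-iodo-3,7-dimethyldeca-3,7-dien-1-yl]-1,5,6-trimethylcyclohex-1-ene
Conditions: I2, PPh3, imidazole, CH2Cl2, 0 °C to rt
Reagents that add atoms: iodine II
Why: Appel-type iodination, in which iodide displaces the oxyphosphonium group of the primary alcohol by SN2.

**Step 14**
Reactants: 22 (5R,6R)-6-[(3E,7E)-10-iodo-3,7-dimethyldeca-3,7-dien-1-yl]-1,5,6-trimethylcyclohex-1-ene; 23 4-bromofuran-2(5H)-one
Product: 25 4-[(3E,7E)-4,8-dimethyl-10-[(1R,6R)-1,2,6-trimethylcyclohex-2-en-1-yl]deca-3,7-dien-1-yl]furan-2(5H)-one, via alkylzinc iodide 24 (not isolated)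
Conditions: 22, Zn dust, LiCl, THF, 40 °C; then 23, Pd(PPh3)4 (5 mol %), THF, rt
Reagents that add atoms: none
Why: Zinc insertion gives a non-basic homoallylic alkylzinc that tolerates the lactone, and Negishi coupling at the C–Br bond of the β-bromobutenolide forms C16–C17.

**Compound list**
1 | (E)-but-2-enal | C/C=C/C=O | starting material
2 | (Z)-2-iodobut-2-enal | C/C=C(\I)C=O | intermediate
3 | (3-ethoxy-3-oxopropyl)zinc bromide | CCOC(=O)CC[Zn]Br | starting material
4 | ethyl (4E)-4-formylhex-4-enoate | C/C=C(/C=O)CCC(=O)OCC | intermediate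
5 | (3E)-pent-3-en-2-one | C/C=C/C(C)=O | starting material
6 | triisopropyl[(3E)-penta-1,3-dien-2-yloxy]silane | C/C=C/C(=C)O[Si](C(C)C)(C(C)C)C(C)C | intermediate
7 | ethyl 3-[(1S,2R,6R)-1-formyl-2,6-dimethyl-4-(triisopropylsilyloxy)cyclohex-3-en-1-yl]propanoate | C[C@@H]1C=C(O[Si](C(C)C)(C(C)C)C(C)C)C[C@@H](C)[C@@]1(C=O)CCC(=O)OCC | intermediate
8 | ethyl 3-[(1S,6R)-1-formyl-2,6-dimethyl-4-oxocyclohex-2-en-1-yl]propanoate | CC1=CC(=O)C[C@@H](C)[C@@]1(C=O)CCC(=O)OCC | intermediate
9 | ethyl 3-[(8S,9R)-8-(1,3-dithiolan-2-yl)-7,9-dimethyl-1,4-dithiaspiro[4.5]dec-6-en-8-yl]propanoate | CC1=CC2(SCCS2)C[C@@H](C)[C@@]1(C3SCCS3)CCC(=O)OCC | intermediate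
10 | ethyl 3-[(1R,6R)-1,2,6-trimethylcyclohex-2-en-1-yl]propanoate | CC1=CCC[C@@H](C)[C@@]1(C)CCC(=O)OCC | intermediate
11 | 3-[(1R,6R)-1,2,6-trimethylcyclohex-2-en-1-yl]propanal | CC1=CCC[C@@H](C)[C@@]1(C)CCC=O | intermediate
12 | (5R,6R)-6-(but-3-yn-1-yl)-1,5,6-trimethylcyclohex-1-ene | CC1=CCC[C@@H](C)[C@@]1(C)CCC#C | intermediate
13 | [(1E)-2-methyl-4-[(1R,6R)-1,2,6-trimethylcyclohex-2-en-1-yl]but-1-en-1-yl]dimethylalumane | CC1=CCC[C@@H](C)[C@@]1(C)CC/C(C)=C/[Al](C)C | intermediate
14 | (5R,6R)-6-[(3E)-4-iodo-3-methylbut-3-en-1-yl]-1,5,6-trimethylcyclohex-1-ene | CC1=CCC[C@@H](C)[C@@]1(C)CC/C(C)=C/I | intermediate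
15 | (4-bromobut-1-yn-1-yl)trimethylsilane | C[Si](C)(C)C#CCCBr | starting material
16 | [4-(trimethylsilyl)but-3-yn-1-yl]zinc bromide | C[Si](C)(C)C#CCC[Zn]Br | intermediate
17 | trimethyl[(5E)-6-methyl-8-[(1R,6R)-1,2,6-trimethylcyclohex-2-en-1-yl]oct-5-en-1-yn-1-yl]silane | CC1=CCC[C@@H](C)[C@@]1(C)CC/C(C)=C/CCC#C[Si](C)(C)C | intermediate
18 | (5R,6R)-1,5,6-trimethyl-6-[(3E)-3-methyloct-3-en-7-yn-1-yl]cyclohex-1-ene | CC1=CCC[C@@H](C)[C@@]1(C)CC/C(C)=C/CCC#C | intermediate
19 | [(1E,5E)-2,6-dimethyl-8-[(1R,6R)-1,2,6-trimethylcyclohex-2-en-1-yl]octa-1,5-dien-1-yl]dimethylalumane | CC1=CCC[C@@H](C)[C@@]1(C)CC/C(C)=C/CC/C(C)=C/[Al](C)C | intermediate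
20 | lithium butyl[(1E,5E)-2,6-dimethyl-8-[(1R,6R)-1,2,6-trimethylcyclohex-2-en-1-yl]octa-1,5-dien-1-yl]dimethylaluminate | CC1=CCC[C@@H](C)[C@@]1(C)CC/C(C)=C/CC/C(C)=C/[Al-](C)(C)CCCC.[Li+] | intermediate
21 | (3E,7E)-4,8-dimethyl-10-[(1R,6R)-1,2,6-trimethylcyclohex-2-en-1-yl]deca-3,7-dien-1-ol | CC1=CCC[C@@H](C)[C@@]1(C)CC/C(C)=C/CC/C(C)=C/CCO | intermediate
22 | (5R,6R)-6-[(3E,7E)-10-iodo-3,7-dimethyldeca-3,7-dien-1-yl]-1,5,6-trimethylcyclohex-1-ene | CC1=CCC[C@@H](C)[C@@]1(C)CC/C(C)=C/CC/C(C)=C/CCI | intermediate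
23 | 4-bromofuran-2(5H)-one | O=C1C=C(Br)CO1 | starting material
24 | [(3E,7E)-4,8-dimethyl-10-[(1R,6R)-1,2,6-trimethylcyclohex-2-en-1-yl]deca-3,7-dien-1-yl]zinc iodide | CC1=CCC[C@@H](C)[C@@]1(C)CC/C(C)=C/CC/C(C)=C/CC[Zn]I | intermediate
25 | 4-[(3E,7E)-4,8-dimethyl-10-[(1R,6R)-1,2,6-trimethylcyclohex-2-en-1-yl]deca-3,7-dien-1-yl]furan-2(5H)-one | CC1=CCC[C@@H](C)[C@@]1(C)CC/C(C)=C/CC/C(C)=C/CCC1=CC(=O)OC1 | target

**Step count**
Total: 14 steps. Longest linear sequence: 13 steps (steps 1, 2 and 4 to 14); step 3 is a one-step branch.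

**Steps most likely to fail**

Step 4. The two faces of the bound α,β-disubstituted enal may not be told apart well enough (low enantiomeric purity), or the silyl dienol ether may be lost to protodesilylation or to addition at the activated formyl group instead of cycloaddition. The fallback sets out from 4 and 6 and gives up catalyst control for separation of diastereomers. The cycloaddition is run with Me2AlCl (CH2Cl2, −78 °C) and should give 7 together with its enantiomer, ent-adduct F1. The conditions of step 5 then give 8 together with its enantiomer, ent-enone aldehyde F2. Acetalisation of the formyl groups with (1R,2R)-1,2-diphenylethane-1,2-diol (pyridinium tosylate, benzene, reflux with water removal) gives the diastereomeric diphenyldioxolane F3 (from 8) and diphenyldioxolane F4 (from F2), which are separated by chromatography. F3 is taken into the conditions of step 6, where ethane-1,2-dithiol/BF3·OEt2 exchange the dioxolane for the dithiolane and thioketalise the enone. The route is rejoined at 9.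

Step 5. Silicon-to-palladium transfer from the bulky enol ether may be slow, or the enol ether may simply be cleaved to the saturated ketone, which would lose the regiochemical information. The fallback sets out from 7. N-Bromosuccinimide (THF, 0 °C) brominates the silyl enol ether at C2 to give the 2-bromo ketone F5. Dehydrobromination with Li2CO3/LiBr in DMF at 100 °C, which can only run towards C1, gives 8, where the route is rejoined.

Step 7. During hydrogenolysis of the allylic C–S bonds hydrogen may be delivered to C1 instead of C3, so that the alkene drifts to C2=C3, or the ring alkene may be saturated by hydrogen-rich nickel. The fallback sets out from 8 and removes the enone oxygen through an allyl cation instead. Aldehyde-selective dithioacetalisation (1 equiv ethane-1,2-dithiol, BF3·OEt2, CH2Cl2, −40 °C) gives the dithiolanyl enone F6. Luche reduction (NaBH4, CeCl3·7H2O, MeOH, −78 °C) gives the allylic alcohol F7. Ionic deoxygenation (Et3SiH, BF3·OEt2, CH2Cl2, −78 °C), in which hydride attacks the unhindered C3 end of the allyl cation, gives the dithiolanyl alkene F8. Radical desulfurisation of the now non-allylic dithiolane (n-Bu3SnH, AIBN, toluene, reflux) gives 10, where the route is rejoined.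

**Further compounds**
F1 | step 4 | ethyl 3-[(1R,2S,6S)-1-formyl-2,6-dimethyl-4-(triisopropylsilyloxy)cyclohex-3-en-1-yl]propanoate | C[C@H]1C=C(O[Si](C(C)C)(C(C)C)C(C)C)C[C@H](C)[C@]1(C=O)CCC(=O)OCC
F2 | step 4 | ethyl 3-[(1R,6S)-1-formyl-2,6-dimethyl-4-oxocyclohex-2-en-1-yl]propanoate | CC1=CC(=O)C[C@H](C)[C@]1(C=O)CCC(=O)OCC
F3 | step 4 | ethyl 3-[(1S,6R)-1-[(4R,5R)-4,5-diphenyl-1,3-dioxolan-2-yl]-2,6-dimethyl-4-oxocyclohex-2-en-1-yl]propanoate | CC1=CC(=O)C[C@@H](C)[C@@]1(C2O[C@H](c3ccccc3)[C@@H](c3ccccc3)O2)CCC(=O)OCC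
F4 | step 4 | ethyl 3-[(1R,6S)-1-[(4R,5R)-4,5-diphenyl-1,3-dioxolan-2-yl]-2,6-dimethyl-4-oxocyclohex-2-en-1-yl]propanoate | CC1=CC(=O)C[C@H](C)[C@]1(C2O[C@H](c3ccccc3)[C@@H](c3ccccc3)O2)CCC(=O)OCC
F5 | step 5 | ethyl 3-[3-bromo-1-formyl-2,6-dimethyl-4-oxocyclohexyl]propanoate (ring stereocentres as in 7, CHBr epimers) | C[C@@H]1C(Br)C(=O)C[C@@H](C)[C@@]1(C=O)CCC(=O)OCC
F6 | step 7 | ethyl 3-[(1S,6R)-1-(1,3-dithiolan-2-yl)-2,6-dimethyl-4-oxocyclohex-2-en-1-yl]propanoate | CC1=CC(=O)C[C@@H](C)[C@@]1(C2SCCS2)CCC(=O)OCC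
F7 | step 7 | ethyl 3-[(1S,6R)-1-(1,3-dithiolan-2-yl)-4-hydroxy-2,6-dimethylcyclohex-2-en-1-yl]propanoate (carbinol epimers) | CC1=CC(O)C[C@@H](C)[C@@]1(C2SCCS2)CCC(=O)OCC
F8 | step 7 | ethyl 3-[(1S,6R)-1-(1,3-dithiolan-2-yl)-2,6-dimethylcyclohex-2-en-1-yl]propanoate | CC1=CCC[C@@H](C)[C@@]1(C2SCCS2)CCC(=O)OCC
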